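Read the ceiling first.

common to all: reagent 1.00 M
- green: substrate 0.500 M; catalyst 0.00100 M
- blue: substrate 1.00 M; catalyst 0.00100 M
- violet: substrate 1.50 M; catalyst 0.00200 M; time 110 min

| green run: time / min | green run: [target] / M | blue run: time / min | blue run: [target] / M |
|---|---|---|---|
| 3.9 | 0.021 | 3.9 | 0.038 |
| 12 | 0.054 | 12 | 0.117 |
| 23 | 0.110 | 23 | 0.213 |
| 36 | 0.157 | 36 | 0.302 |
| 52 | 0.206 | 52 | 0.394 |
| 69 | 0.247 | 69 | 0.488 |
| 89 | 0.296 | 89 | 0.554 |
| 110 | 0.336 | 110 | 0.625 |

(each reading ± 0.004 M)

- how the opening rate goes with [substrate] round the charge of the green run: the exponent of the rate at two percent of substrate gone to target (one fixed amount of target, the same in the runs compared)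
- target in the violet run at 110 min, as a share of the substrate charged

- Overall: substrate + reagent -> target, with catalyst as catalyst.
- Constant volume, constant temperature.
- The analysis sees a species whether free or bound.
- "The second partner" is reagent.
- An order is taken over about fifteen percent of the charge, up and down.

1. The ceiling. Each target takes one reagent, and the violet flask holds less reagent than substrate. So reagent is the limiting reagent, and target stops at 1.00 M, which is 66.7% of the substrate charged.

2. The clock. We replace each curve by a single decay of substrate. Its mean time constant is the elapsed time divided by the logarithm of substrate charged over substrate remaining: in the green run, over 110 min, 98.7 min.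

3. The order. At 23 min the readings give 92.6 min for the green run and 96.0 min for the blue run. Equal clocks would mean order one; these read 0.948, so we take an order near one.

4. The violet curve. The violet flask has twice the catalyst of the green run. We assume the clock shortens by that ratio, to 49.3 min, though both runs so far share one catalyst charge. On this clock we reckon an opening slope of 0.0304 M/min. We place the knee where 0.500 M of substrate remains, and this estimate puts it at 54.2 min.

5. The error. The mean clock of the blue run over 110 min is longer, 112 min. On that clock the knee moves to 61.6 min, still earlier than 110 min. We commit to a share just under the ceiling.

6. The forecast. It gives an order of 0.95 (0.8 to 1.08) and 64% (54% to 66.5%), lower than our ceiling, and it warns: “Catalyst order or substrate saturation could lower it.”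

    catalyst + substrate → catalyst-substrate complex (7.260 /M/min)
    catalyst-substrate complex + reagent → target + catalyst (98.40 /M/min)
    catalyst + reagent ⇌ idle catalyst-reagent complex, settled at all times (0.6570 /M)
    substrate + reagent → target (0.006480 /M/min)

The order comes out at 1.0, and the violet run gives 66.6% of its substrate charged at 110 min, which is 2.6 percentage points above the forecast and against a ceiling of 66.7%. The joining of catalyst and reagent to the idle catalyst-reagent complex makes no difference to that share. On our violet clock of 49.3 min, the asked time is 2.23 time constants. Carried to the blue run, 98.7 min times the logarithm of 2 puts target at half of the substrate charged at 68.4 min, and the blue run arrives there at 74.2 min.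

The data come from a simulation on assumed constants, noise included.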